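Planning a neighbour of this flask with 2.0 M of starting material in place of 0.80 M, I first asked what the flask as charged can give of the target.

    gas phase ⇌ dissolved gas, rate k1*(csat - [dissolved gas]) (k1 = 3.6 min⁻¹, csat = 76 mM)
    starting material + dissolved gas → target (k2 = 0.22 L mol⁻¹ min⁻¹)
    starting material → side product A (k3 = 0.0039 min⁻¹)
    starting material + target → side product B (k4 = 0.063 L mol⁻¹ min⁻¹)
    starting material + protic impurity → quenched substrate (k5 = 0.087 L mol⁻¹ min⁻¹)

starting material 0.80 M; gas phase 76 mM (held); protic impurity 0.400 M; time 2.0 h

* the target standing at 2.0 h, as a percentage of the starting material charged
* concentration of dissolved gas in solution at 2.0 h, in percent of saturation

- percent here means starting material units held: one side product B counts as two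
- at the start none of the gas is dissolved
- run time (flask): 2.0 h

I turned the question round and asked what the numbers would have to say for the gas to hold the target back. The dissolved gas is consumed at 0.176 min⁻¹ at the charge and replaced at 3.6 min⁻¹, and starvation would need these two to be comparable, yet transfer is 20.5 times the faster. So I expected [dissolved gas], from none at the start, to rise on a time scale of about 0.278 min to near 95.3% of saturation and then to climb as [starting material] falls, which makes the second step pseudo-first-order in starting material. That step makes target and the fourth step destroys it, and both rates carry [starting material], which cancels. Target therefore stops growing at a concentration I call the target ceiling, the second rate constant times the saturation concentration divided by the fourth rate constant: 0.265 M. For the target to take up the whole charge, this ceiling would have to reach 0.80 M, and it stands at about a third of that. My reckoning went no further than a bound of 33.1% for the yield.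

The forecast gave 22% and >99.9%, on these grounds: “The gas transfer is much faster than its consumption”. Its yield is an estimate and mine a bound, and it lies beneath my bound.

The simulation gave 22.0% and >99.9%, as the forecast had it, so this flask holds 0.176 M of target, less than the ceiling of 0.265 M, with 0.766% of the starting material left. The ceiling contains no [starting material], so for the neighbour at 2.0 M I kept 0.265 M and divided by the larger charge, which allows 13.2% there. That neighbour gave 12.4%, or 0.248 M of target, a higher concentration than in this flask but a smaller percentage, with side product B at 56.5%.

(The rate constants are assumed, and the outcome is calculated.)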